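**Retrosynthetic overview**
1. Last ring: the seven-membered lactone, by a stereoinvertive 7-exo opening of a (4R,5R)-epoxide at C4 by the C16 acrylic acid (proposed new step); then C5 acetylation and C13 desilylation.
2. First ring: the 14-membered carbocycle, by nickel-catalysed reductive alkyne–aldehyde macrocyclisation (C12–C13 bond, 11E alkene); C13 is then fixed by oxidation and CBS reduction.
3. Linear ynal from (S)-limonene (C1–C5, C13–C17, the C1 stereocentre), Me3Al (C18), oxirane (C6, C7), ethyl (Z)-3-iodobut-2-enoate (C8–C10, C19, the 8Z alkene) and propynylmagnesium bromide (C11, C12, C20).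
4. 4E alkene by zirconium-catalysed carboalumination; C7–C8 by Negishi coupling; (4R,5R)-epoxide by Shi epoxidation while C8=C9 is still an unreactive enoate.
5. Ring order: carbocycle, then lactone.

Assumption: atoms carry the target's cembrane-style labels (C1 = CH bearing the acrylate, C2/C3 = CH2, C4 = C(CH3)–O, C5 = CH–OAc, C6/C7 = CH2, C8(CH3)=C9, C10 = CH2, C11=C12(CH3), C13 = CHOH, C14 = CH2, C15(=C17H2)–C16(=O), methyls C18/C19/C20), so the target is (1S,4S,5R,13R,8Z,11E); PMB = 4-methoxybenzyl, TBS = tert-butyldimethylsilyl, TES = triethylsilyl.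

**Route**

Step 1
Reactants: 1 (S)-(−)-limonene
Product: 4 2-[(1S)-4-methylcyclohex-3-en-1-yl]prop-2-en-1-ol, via C10-allyllithium 2 (not isolated), via dimethyl allylboronate 3 (not isolated)
Conditions: n-BuLi, TMEDA, hexane, rt; B(OMe)3, THF, −78 °C; H2O2, aq. NaOH, 0 °C
Reagents that add atoms: hydrogen peroxide, OO
Why: Allylic metalation of limonene by n-BuLi·TMEDA occurs at the isopropenyl methyl, and borylation then oxidation gives the primary allylic alcohol without touching the ring stereocentre.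

Step 2
Reactants: 4 allylic alcohol
Product: 5 PMB ether of 4
Conditions: NaH, PMBCl, Bu4NI (cat.), THF/DMF, 0 °C → rt
Reagents that add atoms: 4-methoxybenzyl chloride, COc1ccc(CCl)cc1
Why: Williamson ether synthesis on a primary alkoxide; no stereocentre is involved.

Step 3
Reactants: 5 PMB ether
Product: 6 ring 1,2-epoxide of 5 (both epoxide diastereomers)
Conditions: mCPBA, NaHCO3, CH2Cl2, 0 °C
Reagents that add atoms: 3-chloroperoxybenzoic acid, OOC(=O)c1cccc(Cl)c1
Why: Prilezhaev epoxidation is selective for the electron-rich trisubstituted ring alkene over the 1,1-disubstituted allylic-ether alkene, and the epoxide configuration is irrelevant because both carbons become carbonyls.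

Step 4
Reactants: 6 epoxide
Product: 8 (3S)-3-[3-(PMB-oxy)prop-1-en-2-yl]-6-oxoheptanal, via ring 1,2-diol 7 (not isolated)
Conditions: H5IO6, THF/H2O, 0 °C → rt
Reagents that add atoms: water, O
Why: Periodic acid hydrolyses the epoxide and cleaves the resulting glycol (Malaprade cleavage) to the methyl ketone (C4) and the aldehyde (C13); C1 is untouched.

Step 5
Reactants: 8 keto aldehyde
Product: 9 (5S)-7-hydroxy-5-[3-(PMB-oxy)prop-1-en-2-yl]heptan-2-one
Conditions: NaBH(OAc)3, benzene, 60 °C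
Reagents that add atoms: none
Why: Chemoselective hydride reduction, since triacetoxyborohydride reduces aldehydes but not unactivated ketones.

Step 6
Reactants: 9 keto alcohol
Product: 10 (5S)-7-(TBS-oxy)-5-[3-(PMB-oxy)prop-1-en-2-yl]heptan-2-one
Conditions: TBSCl, imidazole, DMF, rt
Reagents that add atoms: tert-butyldimethylsilyl chloride, CC(C)(C)[Si](C)(C)Cl
Why: Standard silylation of a primary alcohol.

Step 7
Reactants: 10 methyl ketone
Product: 12 terminal alkyne (C4≡C5), via enol phosphate 11 (not isolated)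
Conditions: LiN(i-Pr)2, THF, −78 °C; ClP(O)(OEt)2, −78 °C → rt; LiN(i-Pr)2 (2.3 equiv), −78 °C → rt
Reagents that add atoms: none
Why: Negishi's one-pot methyl ketone to alkyne conversion, by kinetic enolisation at CH3, O-phosphorylation and E2 elimination of the enol phosphate.

Step 8
Reactants: 12 alkyne
Product: 15 (3E,7S)-homoallylic alcohol (C7–OH; 4E alkene), via alkenylalane 13 (not isolated), via lithium alkenylalanate 14 (not isolated)
Conditions: Me3Al, Cp2ZrCl2 (25 mol %), CH2Cl2, 0 °C → rt; n-BuLi, hexane/THF, −78 °C; oxirane, −78 °C → rt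
Reagents that add atoms: trimethylaluminium, C[Al](C)C; oxirane, C1CO1
Why: Zirconium-catalysed Negishi carboalumination adds CH3 (C18) and Al syn across the alkyne with CH3 on the internal carbon, which fixes the 4E geometry, and the derived alanate opens oxirane with retention of that geometry.

Step 9
Reactants: 15 homoallylic alcohol
Product: 16 homoallylic iodide (C7–I)
Conditions: I2, PPh3, imidazole, CH2Cl2, 0 °C
Reagents that add atoms: iodine, II
Why: Appel-type (Garegg–Samuelsson) iodination of a primary alcohol.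

Step 10
Reactants: 17 ethyl but-2-ynoate
Product: 18 ethyl (2Z)-3-iodobut-2-enoate
Conditions: NaI, AcOH, 110 °C
Reagents that add atoms: sodium iodide, [Na+].[I-]
Why: Conjugate hydroiodination of the ynoate proceeds by anti addition and gives the Z-β-iodoenoate, which carries the 8Z geometry of the target.

Step 11
Reactants: 16 homoallylic iodide; 18 ethyl (2Z)-3-iodobut-2-enoate
Product: 20 ethyl (2Z,6E,10S)-dienoate (C10 ester; 8Z and 4E alkenes), via alkylzinc iodide 19 (not isolated)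
Conditions: Zn dust, LiCl, THF, 40 °C; then 18, Pd(PPh3)4 (5 mol %), THF, rt
Reagents that add atoms: none
Why: Zinc insertion into the primary iodide and Negishi sp3–sp2 cross-coupling forms C7–C8 with retention of the Z geometry of the iodoenoate.

Step 12
Reactants: 20 dienoate
Product: 21 (4R,5R)-epoxy enoate
Conditions: 1,2:4,5-di-O-isopropylidene-β-D-erythro-2,3-hexodiulo-2,6-pyranose (D-fructose-derived Shi ketone, 30 mol %), KHSO5 (Oxone), K2CO3, Bu4NHSO4, MeCN/CH2(OMe)2/aq. Na2B4O7 buffer, 0 °C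
Reagents that add atoms: potassium peroxymonosulfate, [K+].[O-]S(=O)(=O)OO
Why: Shi asymmetric epoxidation, in which the chiral dioxirane attacks the electron-rich E-trisubstituted C4=C5 alkene through the spiro transition state to give the (4R,5R)-epoxide under reagent control, while the enoate alkene is electron-poor and the 1,1-disubstituted alkene reacts slowly.

Step 13
Reactants: 21 epoxy enoate
Product: 22 (Z)-allylic alcohol (C10–OH)
Conditions: i-Bu2AlH, CH2Cl2, −78 °C
Reagents that add atoms: none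
Why: 1,2-Reduction of the enoate by the aluminium hydride at low temperature leaves the trisubstituted epoxide intact.

Step 14
Reactants: 22 allylic alcohol
Product: 24 (Z)-allylic bromide (C10–Br), via allylic mesylate 23 (not isolated)
Conditions: MsCl, Et3N, CH2Cl2, −40 °C; LiBr, THF, −40 → 0 °C
Reagents that add atoms: lithium bromide, [Li+].[Br-]
Why: Mesylation then SN2 displacement by bromide keeps the Z alkene and avoids acid that would open the epoxide.

Step 15
Reactants: 24 allylic bromide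
Product: 25 skipped enyne (C10–C11≡C12–C20)
Conditions: CH3C≡CMgBr, CuBr·SMe2 (10 mol %), THF, −30 → 0 °C
Reagents that add atoms: 1-propynylmagnesium bromide, CC#C[Mg]Br
Why: Copper-catalysed SN2 coupling of an alkynyl Grignard reagent with a primary allylic bromide gives the 1,4-enyne with retention of the Z alkene.

Step 16
Reactants: 25 enyne silyl ether
Product: 26 primary alcohol (C13–OH)
Conditions: Bu4NF, AcOH, THF, 0 °C → rt
Reagents that add atoms: none
Why: Fluoride desilylation, buffered so that the skipped enyne does not isomerise.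

Step 17
Reactants: 26 alcohol
Product: 27 ynal (C13 aldehyde)
Conditions: Dess–Martin periodinane, NaHCO3, CH2Cl2, 0 °C → rt
Reagents that add atoms: none
Why: Dess–Martin oxidation under buffered, non-acidic conditions; the C1 stereocentre is β to the aldehyde and cannot epimerise.

Step 18
Reactants: 27 ynal
Product: 29 macrocyclic allylic alcohols (14-membered ring; both C13 epimers), via TES ethers 28 (not isolated)
Conditions: Ni(cod)2 (25 mol %), 1,3-bis(2,4,6-trimethylphenyl)imidazolium chloride (IMes·HCl, 25 mol %), KOt-Bu (25 mol %), Et3SiH, THF, rt, slow addition to 0.005 M; then Bu4NF, AcOH, 0 °C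
Reagents that add atoms: none
Why: Nickel-catalysed reductive alkyne–aldehyde macrocyclisation, in which zerovalent nickel–carbene couples alkyne and aldehyde by oxidative cyclisation and the silane cleaves the nickelacycle with syn delivery of H; the small carbene places the new C12–C13 bond at the methyl-bearing alkyne carbon, giving the endocyclic 11E alkene, and both C13 epimers are carried on because C13 is reset in steps 19 and 20.

Step 19
Reactants: 29 allylic alcohols
Product: 30 macrocyclic (11E)-enone (C13 ketone)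
Conditions: Dess–Martin periodinane, NaHCO3, CH2Cl2, 0 °C
Reagents that add atoms: none
Why: Dess–Martin oxidation converges both C13 epimers to one enone under buffered conditions that keep the skipped diene in place.

Step 20
Reactants: 30 enone
Product: 31 (13R)-allylic alcohol
Conditions: (S)-2-methyl-CBS-oxazaborolidine (0.5 equiv), catecholborane, toluene, −78 °C
Reagents that add atoms: none
Why: Corey–Bakshi–Shibata reduction, in which the α-methyl alkenyl arm acts as the large group so the (S)-oxazaborolidine delivers hydride to give the (13R)-alcohol under reagent control, and catecholborane at −78 °C does not hydroborate the alkenes.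

Step 21
Reactants: 31 allylic alcohol
Product: 32 (13R)-TBS ether
Conditions: TBSCl, imidazole, DMAP (cat.), DMF, rt
Reagents that add atoms: tert-butyldimethylsilyl chloride, CC(C)(C)[Si](C)(C)Cl
Why: Silylation with the chloride (not the triflate) spares the acid-sensitive epoxide.

Step 22
Reactants: 32 PMB ether
Product: 33 primary allylic alcohol (C16–OH)
Conditions: DDQ, CH2Cl2/pH 7 buffer, 0 °C
Reagents that add atoms: none
Why: Oxidative cleavage of the PMB ether by single-electron transfer to DDQ under neutral conditions leaves the silyl ether and epoxide untouched.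

Step 23
Reactants: 33 allylic alcohol
Product: 34 2-substituted acrolein (C16 aldehyde)
Conditions: MnO2, CH2Cl2, rt
Reagents that add atoms: none
Why: MnO2 oxidises only the allylic alcohol.

Step 24
Reactants: 34 enal
Product: 35 epoxy acrylic acid (C16 acid)
Conditions: NaClO2, NaH2PO4, 2-methyl-2-butene, t-BuOH/H2O, 0 °C
Reagents that add atoms: sodium chlorite, [Na+].[O-]Cl=O
Why: Pinnick oxidation of the enal, with the alkene scavenger protecting the ring alkenes from HOCl.

Step 25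
Reactants: 35 epoxy acid
Product: 36 (4S,5R)-5-hydroxy ε-lactone (13R-OTBS)
Conditions: (R)-3,3'-bis(2,4,6-triisopropylphenyl)-1,1'-binaphthyl-2,2'-diyl hydrogen phosphate (10 mol %), toluene (0.01 M), 4 Å sieves, 0 °C → rt
Reagents that add atoms: none
Why: Proposed new method: the confined phosphoric acid is proposed to pair with the acrylic acid as a hydrogen-bonded heterodimer while hydrogen-bonding the epoxide oxygen, so the carboxyl C=O oxygen attacks the more substituted, cation-stabilising C4 anti to the breaking C–O bond in a 7-exo closure (8-endo attack at C5 is disfavoured by ring size and charge, and the tight ion pair should suppress hydride shift and E1 loss), which forms the lactone, inverts C4 from R to S and leaves the C5–O bond (R) intact; the closest known reaction type is Brønsted-acid epoxide-opening lactonisation of epoxy acids to five- and six-membered lactones together with phosphoric-acid-catalysed opening of epoxides by carboxylic acids, which to my knowledge has not been shown for a 7-exo closure at a fully substituted epoxide carbon inside a macrocycle.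

Step 26
Reactants: 36 hydroxy lactone
Product: 37 5-acetate (13R-OTBS)
Conditions: Ac2O, pyridine, DMAP (cat.), CH2Cl2, 0 °C → rt
Reagents that add atoms: acetic anhydride, CC(=O)OC(C)=O
Why: DMAP-catalysed acetylation of the only free hydroxyl.

Step 27
Reactants: 37 silyl ether
Product: 38 target CNP0130972.7
Conditions: HF·pyridine, pyridine, THF, 0 °C → rt
Reagents that add atoms: none
Why: Buffered fluoride desilylation frees the C13 hydroxyl without base that could attack the α-methylene lactone or move the acetate.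

**Compound list**
1 | (S)-(−)-limonene, (4S)-1-methyl-4-(prop-1-en-2-yl)cyclohex-1-ene | CC1=CC[C@H](CC1)C(C)=C | starting material
2 | [2-[(1S)-4-methylcyclohex-3-en-1-yl]prop-2-en-1-yl]lithium (not isolated) | CC1=CC[C@H](CC1)C(=C)C[Li] | intermediate
3 | dimethyl [2-[(1S)-4-methylcyclohex-3-en-1-yl]prop-2-en-1-yl]boronate (not isolated) | CC1=CC[C@H](CC1)C(=C)CB(OC)OC | intermediate
4 | 2-[(1S)-4-methylcyclohex-3-en-1-yl]prop-2-en-1-ol | CC1=CC[C@H](CC1)C(=C)CO | intermediate
5 | 1-methoxy-4-[[2-[(1S)-4-methylcyclohex-3-en-1-yl]prop-2-en-1-yl]oxymethyl]benzene | CC1=CC[C@H](CC1)C(=C)COCc1ccc(OC)cc1 | intermediate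
6 | (4S)-1-methyl-4-[3-(PMB-oxy)prop-1-en-2-yl]-7-oxabicyclo[4.1.0]heptane, both epoxide diastereomers | CC12OC1C[C@H](CC2)C(=C)COCc1ccc(OC)cc1 | intermediate
7 | (4S)-1-methyl-4-[3-(PMB-oxy)prop-1-en-2-yl]cyclohexane-1,2-diol, diastereomer mixture (not isolated) | CC1(O)C(O)C[C@H](CC1)C(=C)COCc1ccc(OC)cc1 | intermediate
8 | (3S)-3-[3-(PMB-oxy)prop-1-en-2-yl]-6-oxoheptanal | CC(=O)CC[C@H](C(=C)COCc1ccc(OC)cc1)CC=O | intermediate
9 | (5S)-7-hydroxy-5-[3-(PMB-oxy)prop-1-en-2-yl]heptan-2-one | CC(=O)CC[C@H](C(=C)COCc1ccc(OC)cc1)CCO | intermediate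
10 | (5S)-7-(TBS-oxy)-5-[3-(PMB-oxy)prop-1-en-2-yl]heptan-2-one | CC(=O)CC[C@H](C(=C)COCc1ccc(OC)cc1)CCO[Si](C)(C)C(C)(C)C | intermediate
11 | diethyl (5S)-7-(TBS-oxy)-5-[3-(PMB-oxy)prop-1-en-2-yl]hept-1-en-2-yl phosphate (not isolated) | C=C(OP(=O)(OCC)OCC)CC[C@H](C(=C)COCc1ccc(OC)cc1)CCO[Si](C)(C)C(C)(C)C | intermediate
12 | tert-butyl[[(3S)-3-[3-(PMB-oxy)prop-1-en-2-yl]hept-6-yn-1-yl]oxy]dimethylsilane | C#CCC[C@H](C(=C)COCc1ccc(OC)cc1)CCO[Si](C)(C)C(C)(C)C | intermediate
13 | dimethyl[(1E,5S)-7-(TBS-oxy)-2-methyl-5-[3-(PMB-oxy)prop-1-en-2-yl]hept-1-en-1-yl]alane (not isolated) | C[Al](C)/C=C(\C)CC[C@H](C(=C)COCc1ccc(OC)cc1)CCO[Si](C)(C)C(C)(C)C | intermediate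
14 | lithium butyl(dimethyl)[(1E,5S)-alkenyl]aluminate derived from 13 (not isolated) | [Li+].CCCC[Al-](C)(C)/C=C(\C)CC[C@H](C(=C)COCc1ccc(OC)cc1)CCO[Si](C)(C)C(C)(C)C | intermediate
15 | (3E,7S)-9-(TBS-oxy)-4-methyl-7-[3-(PMB-oxy)prop-1-en-2-yl]non-3-en-1-ol | OCC/C=C(\C)CC[C@H](C(=C)COCc1ccc(OC)cc1)CCO[Si](C)(C)C(C)(C)C | intermediate
16 | tert-butyl[[(3S,6E)-9-iodo-6-methyl-3-[3-(PMB-oxy)prop-1-en-2-yl]non-6-en-1-yl]oxy]dimethylsilane | ICC/C=C(\C)CC[C@H](C(=C)COCc1ccc(OC)cc1)CCO[Si](C)(C)C(C)(C)C | intermediate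
17 | ethyl but-2-ynoate | CC#CC(=O)OCC | starting material
18 | ethyl (2Z)-3-iodobut-2-enoate | CCOC(=O)/C=C(/C)I | intermediate
19 | [(3E,7S)-9-(TBS-oxy)-4-methyl-7-[3-(PMB-oxy)prop-1-en-2-yl]non-3-en-1-yl]zinc iodide (not isolated) | I[Zn]CC/C=C(\C)CC[C@H](C(=C)COCc1ccc(OC)cc1)CCO[Si](C)(C)C(C)(C)C | intermediate
20 | ethyl (2Z,6E,10S)-12-(TBS-oxy)-3,7-dimethyl-10-[3-(PMB-oxy)prop-1-en-2-yl]dodeca-2,6-dienoate | CCOC(=O)/C=C(/C)CC/C=C(\C)CC[C@H](C(=C)COCc1ccc(OC)cc1)CCO[Si](C)(C)C(C)(C)C | intermediate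
21 | ethyl (2Z)-5-[(2R,3R)-3-[(3S)-5-(TBS-oxy)-3-[3-(PMB-oxy)prop-1-en-2-yl]pentyl]-3-methyloxiran-2-yl]-3-methylpent-2-enoate | CCOC(=O)/C=C(/C)CC[C@H]1O[C@]1(C)CC[C@H](C(=C)COCc1ccc(OC)cc1)CCO[Si](C)(C)C(C)(C)C | intermediate
22 | (2Z)-5-[(2R,3R)-3-[(3S)-5-(TBS-oxy)-3-[3-(PMB-oxy)prop-1-en-2-yl]pentyl]-3-methyloxiran-2-yl]-3-methylpent-2-en-1-ol | OC/C=C(/C)CC[C@H]1O[C@]1(C)CC[C@H](C(=C)COCc1ccc(OC)cc1)CCO[Si](C)(C)C(C)(C)C | intermediate
23 | methanesulfonate of 22 (not isolated) | CS(=O)(=O)OC/C=C(/C)CC[C@H]1O[C@]1(C)CC[C@H](C(=C)COCc1ccc(OC)cc1)CCO[Si](C)(C)C(C)(C)C | intermediate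
24 | (Z)-allylic bromide corresponding to 22 (C10–Br) | BrC/C=C(/C)CC[C@H]1O[C@]1(C)CC[C@H](C(=C)COCc1ccc(OC)cc1)CCO[Si](C)(C)C(C)(C)C | intermediate
25 | tert-butyl[[(3S)-5-[(2R,3R)-2-methyl-3-[(3Z)-3-methyloct-3-en-6-yn-1-yl]oxiran-2-yl]-3-[3-(PMB-oxy)prop-1-en-2-yl]pentyl]oxy]dimethylsilane | CC#CC/C=C(/C)CC[C@H]1O[C@]1(C)CC[C@H](C(=C)COCc1ccc(OC)cc1)CCO[Si](C)(C)C(C)(C)C | intermediate
26 | (3S)-5-[(2R,3R)-2-methyl-3-[(3Z)-3-methyloct-3-en-6-yn-1-yl]oxiran-2-yl]-3-[3-(PMB-oxy)prop-1-en-2-yl]pentan-1-ol | CC#CC/C=C(/C)CC[C@H]1O[C@]1(C)CC[C@H](C(=C)COCc1ccc(OC)cc1)CCO | intermediate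
27 | (3S)-5-[(2R,3R)-2-methyl-3-[(3Z)-3-methyloct-3-en-6-yn-1-yl]oxiran-2-yl]-3-[3-(PMB-oxy)prop-1-en-2-yl]pentanal | CC#CC/C=C(/C)CC[C@H]1O[C@]1(C)CC[C@H](C(=C)COCc1ccc(OC)cc1)CC=O | intermediate
28 | 14-membered carbocycle C1–C14 with (1S), (4R,5R)-4,5-epoxide, 8Z and 11E alkenes, CH2=C(CH2OPMB)– on C1 and OTES on C13, both C13 epimers (not isolated) | C=C(COCc1ccc(OC)cc1)[C@@H]1CC(O[Si](CC)(CC)CC)/C(C)=C/C/C=C(/C)CC[C@H]2O[C@]2(C)CC1 | intermediate
29 | as 28 with free C13–OH, both C13 epimers | C=C(COCc1ccc(OC)cc1)[C@@H]1CC(O)/C(C)=C/C/C=C(/C)CC[C@H]2O[C@]2(C)CC1 | intermediate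
30 | as 29 with C13 ketone: (1S,4R,5R,8Z,11E)-epoxy enone | C=C(COCc1ccc(OC)cc1)[C@@H]1CC(=O)/C(C)=C/C/C=C(/C)CC[C@H]2O[C@]2(C)CC1 | intermediate
31 | (1S,4R,5R,13R,8Z,11E)-epoxy allylic alcohol, C16–OPMB | C=C(COCc1ccc(OC)cc1)[C@@H]1C[C@@H](O)/C(C)=C/C/C=C(/C)CC[C@H]2O[C@]2(C)CC1 | intermediate
32 | 13-O-TBS ether of 31 | C=C(COCc1ccc(OC)cc1)[C@@H]1C[C@@H](O[Si](C)(C)C(C)(C)C)/C(C)=C/C/C=C(/C)CC[C@H]2O[C@]2(C)CC1 | intermediate
33 | as 32 with free C16–OH (2-substituted allyl alcohol on C1) | C=C(CO)[C@@H]1C[C@@H](O[Si](C)(C)C(C)(C)C)/C(C)=C/C/C=C(/C)CC[C@H]2O[C@]2(C)CC1 | intermediate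
34 | as 33 with C16 aldehyde (2-substituted acrolein) | C=C(C=O)[C@@H]1C[C@@H](O[Si](C)(C)C(C)(C)C)/C(C)=C/C/C=C(/C)CC[C@H]2O[C@]2(C)CC1 | intermediate
35 | as 33 with C16 carboxylic acid: (1S,4R,5R,13R,8Z,11E)-epoxy acrylic acid | C=C(C(=O)O)[C@@H]1C[C@@H](O[Si](C)(C)C(C)(C)C)/C(C)=C/C/C=C(/C)CC[C@H]2O[C@]2(C)CC1 | intermediate
36 | (1S,4S,5R,13R,8Z,11E)-5-hydroxy-13-(TBS-oxy)cembra-8,11,15(17)-trien-16,4-olide | C=C1C(=O)O[C@@]2(C)CC[C@H]1C[C@@H](O[Si](C)(C)C(C)(C)C)/C(C)=C/C/C=C(/C)CC[C@H]2O | intermediate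
37 | 5-acetate of 36 | C=C1C(=O)O[C@@]2(C)CC[C@H]1C[C@@H](O[Si](C)(C)C(C)(C)C)/C(C)=C/C/C=C(/C)CC[C@H]2OC(C)=O | intermediate
38 | CNP0130972.7, (1S,4S,5R,13R,8Z,11E)-5-acetoxy-13-hydroxycembra-8,11,15(17)-trien-16,4-olide | C=C1C(=O)O[C@@]2(C)CC[C@H]1C[C@@H](O)/C(C)=C/C/C=C(/C)CC[C@H]2OC(C)=O | target

**Step count and risks**
Total step count: 27. Longest linear sequence: 26 (steps 1–9 and 11–27 from (S)-limonene); step 10 makes the side fragment.

Steps most likely to fail:

Step 25 (the proposed lactonisation). The risks are hydride shift to a ketone, E1 loss to an allylic alcohol, or no closure for conformational reasons. The fallback uses known chemistry and runs from epoxy acid 35 to acetate 37. Dilute HClO4 in THF/H2O at 0 °C opens the epoxide with water at the tertiary C4 with inversion and gives the (4S,5R)-dihydroxy acid F7. Ac2O/pyridine acetylates only the secondary C5–OH and gives the 5-acetoxy-4-hydroxy acid F8. 2,4,6-Trichlorobenzoyl chloride and Et3N give the Yamaguchi mixed anhydride F9, which is added slowly to DMAP in toluene at 80 °C so that the tertiary C4–OH is acylated, and the route is rejoined at 37.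

Step 18 (macrocyclisation). The risks are oligomerisation, C–C bond formation at the wrong alkyne carbon, and nickel insertion into the allylic ether. The fallback runs from enyne 25 to alcohols 29. Hydrozirconation with excess Cp2Zr(H)Cl (THF, rt, equilibrated so that zirconium sits on the methyl-bearing carbon) gives the alkenylzirconocene chloride F3, and I2 gives the (E)-2-iodoalkene F4. Bu4NF gives the primary alcohol F5 and Dess–Martin oxidation gives the iodo aldehyde F6. A Nozaki–Hiyama–Kishi macrocyclisation (CrCl2, NiCl2 cat., DMSO/THF, high dilution) then forms C12–C13 and returns to 29.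

Step 8 (one-pot carboalumination and oxirane opening). The risks are sluggish reaction of the alanate with oxirane and transfer of methyl instead of the alkenyl group. The fallback runs from alkyne 12 to alcohol 15. The same carboalumination (alkenylalane 13) is quenched with I2 to give the isolable (E)-vinyl iodide F1. t-BuLi (Et2O, −78 °C) gives the vinyllithium F2, which opens oxirane in the presence of BF3·OEt2 and returns to 15.

**Further compounds**
F1 | step 8 | tert-butyl[[(3S,6E)-7-iodo-6-methyl-3-[3-(PMB-oxy)prop-1-en-2-yl]hept-6-en-1-yl]oxy]dimethylsilane | I/C=C(\C)CC[C@H](C(=C)COCc1ccc(OC)cc1)CCO[Si](C)(C)C(C)(C)C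
F2 | step 8 | (E)-vinyllithium from F1 (not isolated) | [Li]/C=C(\C)CC[C@H](C(=C)COCc1ccc(OC)cc1)CCO[Si](C)(C)C(C)(C)C
F3 | step 18 | (E)-alkenylzirconocene chloride from 25, Zr on C12 (not isolated) | C/C(=C\C/C=C(/C)CC[C@H]1O[C@]1(C)CC[C@H](C(=C)COCc1ccc(OC)cc1)CCO[Si](C)(C)C(C)(C)C)[Zr](Cl)(C1C=CC=C1)C1C=CC=C1
F4 | step 18 | (11E)-12-iodo alkene from 25: oxirane bearing (3Z,6E)-7-iodo-3-methylocta-3,6-dien-1-yl, C13–OTBS | C/C(I)=C\C/C=C(/C)CC[C@H]1O[C@]1(C)CC[C@H](C(=C)COCc1ccc(OC)cc1)CCO[Si](C)(C)C(C)(C)C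
F5 | step 18 | primary alcohol from F4 (C13–OH) | C/C(I)=C\C/C=C(/C)CC[C@H]1O[C@]1(C)CC[C@H](C(=C)COCc1ccc(OC)cc1)CCO
F6 | step 18 | iodo aldehyde from F5 (C13 aldehyde) | C/C(I)=C\C/C=C(/C)CC[C@H]1O[C@]1(C)CC[C@H](C(=C)COCc1ccc(OC)cc1)CC=O
F7 | step 25 | (1S,4S,5R,13R,8Z,11E)-4,5-dihydroxy acid, 13-OTBS | C=C(C(=O)O)[C@@H]1C[C@@H](O[Si](C)(C)C(C)(C)C)/C(C)=C/C/C=C(/C)CC[C@@H](O)[C@@](C)(O)CC1
F8 | step 25 | 5-acetoxy-4-hydroxy acid from F7 | C=C(C(=O)O)[C@@H]1C[C@@H](O[Si](C)(C)C(C)(C)C)/C(C)=C/C/C=C(/C)CC[C@@H](OC(C)=O)[C@@](C)(O)CC1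
F9 | step 25 | mixed anhydride of F8 with 2,4,6-trichlorobenzoic acid (not isolated) | C=C(C(=O)OC(=O)c2c(Cl)cc(Cl)cc2Cl)[C@@H]1C[C@@H](O[Si](C)(C)C(C)(C)C)/C(C)=C/C/C=C(/C)CC[C@@H](OC(C)=O)[C@@](C)(O)CC1
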